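(The data come from a simulation on assumed constants; noise was put on by code.)

| setting | west | south-east | north | east | south |
|---|---|---|---|---|---|
| starting material | 120 mM | 48.0 mM | 180 mM | 120 mM | 250 mM |
| reagent | 144 mM | 72.0 mM | 144 mM | 144 mM | 144 mM |
| target |  |  |  | 36.0 mM |  |
| time |  |  |  |  | 97 min |

| run | time / min | [target] / mM |
|---|---|---|
| west run | 4.3 | 13.2 |
| west run | 13 | 32.2 |
| west run | 25 | 44.9 |
| west run | 40 | 55.2 |
| west run | 57 | 61.5 |
| west run | 76 | 65.2 |
| west run | 97 | 68.4 |
| south-east run | 4.3 | 1.8 |
| south-east run | 13 | 6.2 |
| south-east run | 25 | 9.6 |
| south-east run | 40 | 13.5 |
| south-east run | 57 | 15.4 |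
| south-east run | 76 | 16.9 |
| south-east run | 97 | 20.7 |
| north run | 4.3 | 19.8 |
| north run | 13 | 43.1 |
| north run | 25 | 60.4 |
| north run | 40 | 73.0 |
| north run | 57 | 80.5 |
| north run | 76 | 86.9 |
| north run | 97 | 90.4 |
| east run | 4.3 | 48.7 |
| east run | 13 | 66.1 |
| east run | 25 | 79.2 |
| east run | 40 | 88.0 |
| east run | 57 | 92.7 |
| east run | 76 | 97.0 |
| east run | 97 | 98.9 |

(standard deviation of a reading: 0.6 mM)

- Overall: starting material + reagent -> target.
- Constant volume, constant temperature.
- An order is taken over about fifteen percent of the charge, up and down.

1. the exponent of [reagent] in the starting rate at the charge of the west run (at the point where two percent of the starting material have become target)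
2. the exponent of [starting material] in the starting rate at the charge of the west run (at the point where two percent of the starting material have become target) (one fixed amount of target, the same in the runs compared)
3. target in the south run at 97 min, as a share of the starting material charged

The ratio I carried was the last-reading quotient, [target]/([starting material][reagent]) at 97 min in the north run (a reaction quotient), with each lower term taken as its charge minus the target made, one reagent per target as the overall equation is written: 0.0188 mM⁻¹.

The west run is its neighbour, with the same reagent and less starting material, and there the same ratio read 0.0175 mM⁻¹, a little lower than in the north run. The two quotients lay close, but they only describe the last readings and set no limit, for the north run was still rising there, from 86.9 mM to 90.4 mM. At its last reading the north run stood at 50.2% of its starting material against 57.0% in the west run, with 53.6 mM of reagent left by the subtraction against 75.6 mM.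

The south run has the same reagent again, and as a working estimate I set its last-reading quotient equal to that of the north run, its nearest charge, and solved the resulting quadratic for the target. That gave me 105 mM, or 42.1% of the starting material charged.

The forecast said 42%, within 40.3% to 43.7%, with exponents 1.5 in reagent (from 1.1 to 1.9) and 1 in starting material (from 0.8 to 1.2). Its ground was that the stall “points to a reversible reaction”.

The south run gave 42.5% of its starting material as target, or 106 mM, and the exponents came to 1.6 in reagent and 1.0 in starting material. The steps behind the readings were these:

    starting material + reagent → target (0.08400 L mol⁻¹ min⁻¹)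
    starting material + 2 reagent → target + reagent (0.8520 L² mol⁻² min⁻¹)
    target + reagent → side product (0.01752 L mol⁻¹ min⁻¹)
    starting material → decomposed substrate (0.005952 min⁻¹)

They hold side product and decomposed substrate, which the quotient's subtraction does not book, and a fit with the main steps alone left residuals of 7.6 times the scatter. The south run's quotient came to 0.0197 mM⁻¹. To pass the forecast's high end, 109 mM, it needed more than 0.0223 mM⁻¹. The east run, read the same way, stood lower than that, at 0.0214 mM⁻¹.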